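The route disconnects the ketone C(=O)–CH2 bond of the deoxybenzoin. The feature exploited is the phenolic oxygen on C7 of the chromene benzo ring, which sits ortho to the acyl carbon on C6. It carries the 4-methoxyphenylacetyl unit as an ester, so that the ester enolate can attack the neighbouring C6 methyl ester. In one operation this intramolecular Claisen condensation forms the C–C bond and closes a pyranone ring, giving a 3-aryl-4-hydroxycoumarin. The precursor is a 2,2-dimethyl-2H-chromene bearing OMe at C5, CO2Me at C6 and the arylacetate on O7. Alkaline lactone opening and loss of CO2 then release the target.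

Key step: step 7

Remark: chromene numbering (O1, C2 with the two methyls, C3=C4, C4a, C5 to C8, C8a) is used for all bicyclic compounds. The target has no stereocentre, so no stereochemical control is needed.

Step 1
Reactants: 1 methyl 2,4,6-trihydroxybenzoate; 2 3-chloro-3-methylbut-1-yne
Product: 3 methyl 2,6-dihydroxy-4-[(2-methylbut-3-yn-2-yl)oxy]benzoate
Conditions: DBU (1.2 equiv), CuCl2·2H2O (1 mol%), MeCN, 0 °C
Reagents that add atoms: none
Why: Copper-catalysed O-propargylation of a phenol by a tertiary propargylic chloride; the 4-OH, para to the ester and the only hydroxyl not held in a hydrogen bond to it, is the most acidic and most nucleophilic, so one equivalent of electrophile should etherify it alone.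

Step 2
Reactants: 3 methyl 2,6-dihydroxy-4-[(2-methylbut-3-yn-2-yl)oxy]benzoate
Product: 4 methyl 2-hydroxy-6-(methoxymethoxy)-4-[(2-methylbut-3-yn-2-yl)oxy]benzoate
Conditions: MOMCl (1.1 equiv), iPr2NEt, CH2Cl2, 0 °C to rt
Reagents that add atoms: chloromethyl methyl ether, COCCl
Why: Base-mediated O-alkylation (MOM ether formation) of one of two equivalent phenols; once one is capped, the other is locked in a strong hydrogen bond to the ester carbonyl and reacts much more slowly, so the reaction should stop at the mono-ether.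

Step 3
Reactants: 4 methyl 2-hydroxy-6-(methoxymethoxy)-4-[(2-methylbut-3-yn-2-yl)oxy]benzoate
Product: 7 methyl 5-hydroxy-7-(methoxymethoxy)-2,2-dimethyl-2H-chromene-6-carboxylate, via allenylphenol 5 (not isolated), via quinone methide 6 (not isolated)
Conditions: o-xylene, reflux, N2
Reagents that add atoms: none
Why: Thermal aryl propargyl ether Claisen rearrangement gives allenylphenol 5, a 1,5-hydrogen shift gives quinone methide 6 and an oxa-6π electrocyclisation closes the pyran; the hydrogen bond from the free 2-OH to the ester fixes double-bond character in the C3–C4 ring bond of the benzoate, so the [3,3] shift should go to C3 beside the free hydroxyl, as in 2-hydroxy-4-propargyloxy aryl carbonyl compounds, with the MOM ether next to C5 adding a steric bias in the same sense.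

Step 4
Reactants: 7 methyl 5-hydroxy-7-(methoxymethoxy)-2,2-dimethyl-2H-chromene-6-carboxylate
Product: 8 methyl 5-methoxy-7-(methoxymethoxy)-2,2-dimethyl-2H-chromene-6-carboxylate
Conditions: MeI, K2CO3, DMF, 50 °C
Reagents that add atoms: iodomethane, CI
Why: Williamson O-methylation of the hydrogen-bonded 5-OH, the only free hydroxyl; carbonate in warm DMF breaks the chelate, and the MOM ether, the methyl ester and the chromene olefin are inert under these conditions.

Step 5
Reactants: 8 methyl 5-methoxy-7-(methoxymethoxy)-2,2-dimethyl-2H-chromene-6-carboxylate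
Product: 9 methyl 7-hydroxy-5-methoxy-2,2-dimethyl-2H-chromene-6-carboxylate
Conditions: aq. HCl (0.5 equiv), MeOH, 40 °C
Reagents that add atoms: none
Why: Acid-catalysed acetal exchange (MOM cleavage) in methanol; an aryl MOM ether ortho to a carbonyl group is cleaved readily, and dilute acid at 40 °C should be tolerated by the 2,2-dimethyl-2H-chromene, the aryl methyl ether and the hindered methyl ester.

Step 6
Reactants: 9 methyl 7-hydroxy-5-methoxy-2,2-dimethyl-2H-chromene-6-carboxylate; 10 4-methoxyphenylacetyl chloride
Product: 11 methyl 5-methoxy-7-{[(4-methoxyphenyl)acetyl]oxy}-2,2-dimethyl-2H-chromene-6-carboxylate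
Conditions: pyridine, DMAP (cat.), CH2Cl2, 0 °C to rt
Reagents that add atoms: none
Why: O-acylation of a phenol by an acid chloride under nucleophilic catalysis; pyridine in place of a trialkylamine keeps ketene formation from the arylacetyl chloride low, and 9 has no other acylable group.

Step 7
Reactants: 11 methyl 5-methoxy-7-{[(4-methoxyphenyl)acetyl]oxy}-2,2-dimethyl-2H-chromene-6-carboxylate
Product: 14 4-hydroxy-5-methoxy-3-(4-methoxyphenyl)-8,8-dimethyl-2H,8H-pyrano[3,2-g]chromen-2-one, via lithium ester enolate 12 (not isolated), via lithium 4-oxidocoumarin 13 (not isolated)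
Conditions: LiN(SiMe3)2 (2.5 equiv), THF, −78 °C to 0 °C, 11 added to the base; then 1 M HCl
Reagents that add atoms: none
Why: LiN(SiMe3)2 removes a benzylic α-hydrogen of the arylacetate to give enolate 12, whose carbon adds to the carbonyl of the C6 methyl ester; addition–elimination with loss of methoxide forms the ketone C(=O)–C bond and the coumarin ring, which is held as its lithium 4-oxido salt 13 until acid work-up gives 14. The closest known reaction type is the base-mediated cyclisation of methyl 2-(arylacetoxy)benzoates to 3-aryl-4-hydroxycoumarins, an intramolecular Claisen (Dieckmann-type) condensation. The pyranone ring closes in a 6-exo-trig mode with respect to the attacked ester carbonyl (6-enolendo-exo-trig in enolate terms), a favoured closure; no stereocentre is formed. What has to be controlled is chemoselectivity: the enolate carbon must be acylated by the C6 ester faster than the aryl ester is cleaved, transferred to another oxygen or lost as a ketene. A hindered amide base that does not add to esters, used in excess so that the methoxide set free finds no unreacted aryl ester, the proximity imposed by the ortho tether on an otherwise hindered di-ortho-substituted benzoate, and the drain of the product into the delocalised anion 13 should secure this.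

Step 8
Reactants: 14 4-hydroxy-5-methoxy-3-(4-methoxyphenyl)-8,8-dimethyl-2H,8H-pyrano[3,2-g]chromen-2-one
Product: 16 1-(7-hydroxy-5-methoxy-2,2-dimethyl-2H-chromen-6-yl)-2-(4-methoxyphenyl)ethan-1-one, via β-keto acid 15 (not isolated)
Conditions: KOH (10% aq.), EtOH, reflux, N2; then 2 M HCl, 0 °C to rt
Reagents that add atoms: none
Why: Alkaline lactone hydrolysis of the 4-hydroxycoumarin followed by decarboxylation of β-keto acid 15, the classical degradation of 4-hydroxycoumarins to 2-hydroxyaryl ketones; the oxygen freed from the lactone becomes the C7 hydroxyl, the hindered di-ortho-substituted ketone should resist retro-Claisen attack by hydroxide, and the chromene and the methyl ethers are stable to base.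

Compound list
1 | methyl 2,4,6-trihydroxybenzoate | COC(=O)c1c(O)cc(O)cc1O | starting material
2 | 3-chloro-3-methylbut-1-yne | CC(C)(Cl)C#C | starting material
3 | methyl 2,6-dihydroxy-4-[(2-methylbut-3-yn-2-yl)oxy]benzoate | COC(=O)c1c(O)cc(OC(C)(C)C#C)cc1O | intermediate
4 | methyl 2-hydroxy-6-(methoxymethoxy)-4-[(2-methylbut-3-yn-2-yl)oxy]benzoate | COC(=O)c1c(O)cc(OC(C)(C)C#C)cc1OCOC | intermediate
5 | methyl 2,4-dihydroxy-6-(methoxymethoxy)-3-(3-methylbuta-1,2-dien-1-yl)benzoate (allenylphenol) | COC(=O)c1c(O)c(C=C=C(C)C)c(O)cc1OCOC | intermediate (not isolated)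
6 | methyl (3Z)-2-hydroxy-6-(methoxymethoxy)-3-(3-methylbut-2-en-1-ylidene)-4-oxocyclohexa-1,5-diene-1-carboxylate (quinone methide) | COC(=O)C1=C(O)/C(=C/C=C(C)C)C(=O)C=C1OCOC | intermediate (not isolated)
7 | methyl 5-hydroxy-7-(methoxymethoxy)-2,2-dimethyl-2H-chromene-6-carboxylate | COC(=O)c1c(O)c2C=CC(C)(C)Oc2cc1OCOC | intermediate
8 | methyl 5-methoxy-7-(methoxymethoxy)-2,2-dimethyl-2H-chromene-6-carboxylate | COC(=O)c1c(OC)c2C=CC(C)(C)Oc2cc1OCOC | intermediate
9 | methyl 7-hydroxy-5-methoxy-2,2-dimethyl-2H-chromene-6-carboxylate | COC(=O)c1c(OC)c2C=CC(C)(C)Oc2cc1O | intermediate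
10 | 4-methoxyphenylacetyl chloride | COc1ccc(CC(=O)Cl)cc1 | starting material
11 | methyl 5-methoxy-7-{[(4-methoxyphenyl)acetyl]oxy}-2,2-dimethyl-2H-chromene-6-carboxylate | COC(=O)c1c(OC(=O)Cc2ccc(OC)cc2)cc2OC(C)(C)C=Cc2c1OC | intermediate
12 | lithium 1-{[5-methoxy-6-(methoxycarbonyl)-2,2-dimethyl-2H-chromen-7-yl]oxy}-2-(4-methoxyphenyl)ethen-1-olate (enolate geometry not defined) | COC(=O)c1c(OC([O-])=Cc2ccc(OC)cc2)cc2OC(C)(C)C=Cc2c1OC.[Li+] | intermediate (not isolated)
13 | lithium 5-methoxy-3-(4-methoxyphenyl)-8,8-dimethyl-2-oxo-2H,8H-pyrano[3,2-g]chromen-4-olate | COc1ccc(cc1)C1=C([O-])c2c(OC)c3C=CC(C)(C)Oc3cc2OC1=O.[Li+] | intermediate (not isolated)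
14 | 4-hydroxy-5-methoxy-3-(4-methoxyphenyl)-8,8-dimethyl-2H,8H-pyrano[3,2-g]chromen-2-one | COc1ccc(cc1)C1=C(O)c2c(OC)c3C=CC(C)(C)Oc3cc2OC1=O | intermediate
15 | 3-(7-hydroxy-5-methoxy-2,2-dimethyl-2H-chromen-6-yl)-2-(4-methoxyphenyl)-3-oxopropanoic acid (racemic, labile centre; present as its potassium salt) | COc1ccc(cc1)C(C(=O)O)C(=O)c1c(O)cc2OC(C)(C)C=Cc2c1OC | intermediate (not isolated)
16 | 1-(7-hydroxy-5-methoxy-2,2-dimethyl-2H-chromen-6-yl)-2-(4-methoxyphenyl)ethan-1-one | COc1ccc(CC(=O)c2c(O)cc3c(c2OC)C=CC(C)(C)O3)cc1 | target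

Total step count: 8
Longest linear sequence: 8 steps (1 to 16)

Steps most likely to fail

Step 7. The aryl ester enolate may fragment into an arylketene and the phenoxide, or pass its acyl group to another oxygen, faster than it closes onto the hindered C6 ester. The fallback sets out from 8 and comes back at 16, and makes the ketone by addition of a benzyl organometallic to an aldehyde. LiAlH4 in THF at 0 °C reduces the ester of 8 to [5-methoxy-7-(methoxymethoxy)-2,2-dimethyl-2H-chromen-6-yl]methanol F1. MnO2 in CH2Cl2 oxidises this benzylic alcohol to 5-methoxy-7-(methoxymethoxy)-2,2-dimethyl-2H-chromene-6-carbaldehyde F2. 4-Methoxybenzylmagnesium chloride in THF at −78 °C adds to give racemic 1-[5-methoxy-7-(methoxymethoxy)-2,2-dimethyl-2H-chromen-6-yl]-2-(4-methoxyphenyl)ethan-1-ol F3. Dess–Martin periodinane with NaHCO3 in CH2Cl2 oxidises it to 1-[5-methoxy-7-(methoxymethoxy)-2,2-dimethyl-2H-chromen-6-yl]-2-(4-methoxyphenyl)ethan-1-one F4. Methanolic HCl at 40 °C then removes the MOM group to give 16.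

Step 3. The sigmatropic shift may divide between the two ortho carbons if the hydrogen bond does not bias it enough, and the acetal may be lost on prolonged heating. The fallback sets out from 3 and comes back at 9. It replaces the small acetal by a bulky silyl ether that shields C5 and is later removed by fluoride, without acid. TIPSOTf (1.05 equiv) and 2,6-lutidine in CH2Cl2 at −40 °C convert 3 into methyl 2-hydroxy-4-[(2-methylbut-3-yn-2-yl)oxy]-6-[tri(propan-2-yl)silyloxy]benzoate F5. Heating in o-xylene gives methyl 5-hydroxy-2,2-dimethyl-7-[tri(propan-2-yl)silyloxy]-2H-chromene-6-carboxylate F6. MeI and K2CO3 in refluxing acetone give methyl 5-methoxy-2,2-dimethyl-7-[tri(propan-2-yl)silyloxy]-2H-chromene-6-carboxylate F7. Bu4NF buffered with AcOH in THF at 0 °C then frees the phenol 9.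

Step 1. Etherification may spread over more than one hydroxyl or onto a ring carbon, and the tertiary chloride may eliminate before it is captured. The fallback sets out from 1 and comes back at 7, and builds the pyran ring without a propargyl ether. Condensation of 1 with 3-methylbut-2-enal, catalysed by ethylenediammonium diacetate in refluxing toluene (Knoevenagel-type condensation, then oxa-6π closure through the non-hydrogen-bonded 4-oxygen), should give methyl 5,7-dihydroxy-2,2-dimethyl-2H-chromene-6-carboxylate F8. MOMCl (1.0 equiv) and iPr2NEt in CH2Cl2 at 0 °C then cap the less hindered 7-OH, since the 5-OH is shielded by the ring fusion and the C4 hydrogen, giving 7.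

Further compounds
F1 | step 7 | [5-methoxy-7-(methoxymethoxy)-2,2-dimethyl-2H-chromen-6-yl]methanol | OCc1c(OC)c2C=CC(C)(C)Oc2cc1OCOC
F2 | step 7 | 5-methoxy-7-(methoxymethoxy)-2,2-dimethyl-2H-chromene-6-carbaldehyde | O=Cc1c(OC)c2C=CC(C)(C)Oc2cc1OCOC
F3 | step 7 | 1-[5-methoxy-7-(methoxymethoxy)-2,2-dimethyl-2H-chromen-6-yl]-2-(4-methoxyphenyl)ethan-1-ol (racemic) | COc1ccc(CC(O)c2c(OC)c3C=CC(C)(C)Oc3cc2OCOC)cc1
F4 | step 7 | 1-[5-methoxy-7-(methoxymethoxy)-2,2-dimethyl-2H-chromen-6-yl]-2-(4-methoxyphenyl)ethan-1-one | COc1ccc(CC(=O)c2c(OC)c3C=CC(C)(C)Oc3cc2OCOC)cc1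
F5 | step 3 | methyl 2-hydroxy-4-[(2-methylbut-3-yn-2-yl)oxy]-6-[tri(propan-2-yl)silyloxy]benzoate | COC(=O)c1c(O)cc(OC(C)(C)C#C)cc1O[Si](C(C)C)(C(C)C)C(C)C
F6 | step 3 | methyl 5-hydroxy-2,2-dimethyl-7-[tri(propan-2-yl)silyloxy]-2H-chromene-6-carboxylate | COC(=O)c1c(O)c2C=CC(C)(C)Oc2cc1O[Si](C(C)C)(C(C)C)C(C)C
F7 | step 3 | methyl 5-methoxy-2,2-dimethyl-7-[tri(propan-2-yl)silyloxy]-2H-chromene-6-carboxylate | COC(=O)c1c(OC)c2C=CC(C)(C)Oc2cc1O[Si](C(C)C)(C(C)C)C(C)C
F8 | step 1 | methyl 5,7-dihydroxy-2,2-dimethyl-2H-chromene-6-carboxylate | COC(=O)c1c(O)cc2OC(C)(C)C=Cc2c1O
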